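You asked which flask ends with the longer chains and how long those chains are, and you sent your forecast along as the hunch to beat.

| flask | Q | G | E | time | remark |
|---|---|---|---|---|---|
| cedar | 0.10 M (fed, over 50 s) | 0.0200 M | 0.20 mM | 3.0 min | the fed solution adds 1.0 times the starting volume |
| birch | 0.030 M (fed, over 50 s) | 0.0200 M | 0.20 mM | 3.0 min | the fed solution adds 1.0 times the starting volume |

    Q + D → Z + D, rate k1*[D]*[Q] (k1 = 1.7 × 10⁵ L mol⁻¹ s⁻¹)
    G + Q → G.Q (k2 = 1.6 L mol⁻¹ s⁻¹)
    Q + J → D + Z (k3 = 7.4 × 10⁵ L mol⁻¹ s⁻¹)
    2 D → D2 (k4 = 9 × 10⁷ L mol⁻¹ s⁻¹)
    E → 2 J (k5 = 0.022 s⁻¹)

- a doubled species enters its step squared and goes two at a time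
- every charge counts on the volume at the start, and the solution that is fed holds the whole dose
- the average divides the monomer in chains by the number of chains, living and dead together; two radicals that join make one chain
- run time (cedar): 3.0 min

- which of the two ends with the longer chains by the average number of monomer units in a chain (living and dead chains, two that joined counted as one) ("neither" if they lie within 10 %) (cedar / birch / neither)
- average number of monomer units in a chain (living and dead chains, two that joined counted as one) at the end, cedar
- average number of monomer units in a chain (living and dead chains, two that joined counted as one) at the end, birch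

**Counting chains.** I held the radicals steady: each E spent gave two J, each J gave a D, and two D joined into one chain, so chains equalled E spent, 98.1 % of its charge by 3.0 min. I carried the Q charged per E spent, 510 in cedar and 153 in birch; the average is that number times the fraction of Q ending in chains.

**Splitting Q.** I reckoned steady D as the square root of k5 E over k4, so at the start Q went to chains and to G in the ratio 1.17, a selectivity factor, which by this reckoning offered a fraction 0.540 of Q to chains. In cedar the G charge equalled 0.200 of the Q charge, less than the 0.460 the split offered it, so I capped G.Q there. With the volume taken as doubled from the start, the exposure to D, meaning k1 D summed over the run as E decayed, came to 2.08, which by my reckoning left a fraction 0.125 of the Q in cedar and gave 344. In birch the G charge equalled 0.667 of the Q charge, more than that offer, so I let the Q in birch divide by the split and gave 82.6. My answer was cedar.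

**Your forecast.** It said cedar, with 328 for cedar and 81 for birch, numbers of its own from stepping Q and G by hand, and it counted chains as I did: “Pairing gives 1.96×10⁻⁴ chains in both runs”.

**The flask.** The longer chains stood in cedar, at 326 against 81.3 in birch. For cedar with E cut to 5.0 × 10⁻⁵ M, the Q per E spent rose to 2040, the exposure fell with the square root of the E charge to 1.04, and with G.Q still capped at 0.200 the reckoning gave 911. That flask ended with 44.0 % of its Q in chains, 36 % of its Q left, and an average of 896.

The constants were set for the occasion.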